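**Assumption:** the SMILES is read as (3S,5R) in oxolan-2-one numbering (3-OH cis to CHCl2). The ligand enantiomer in step 4 is chosen to give the (R) lactone.

## Retrosynthetic overview

1. Last ring: the pyranone ring of the isocoumarin, by carboxylate-directed C–H acylmethylation and cyclodehydration of 2-hydroxy-4-methoxybenzoic acid with a β-keto sulfoxonium ylide (C4–C4a, then O2–C3).
2. The ylide comes from the CH2CO2H arm of the α-hydroxy-γ-lactone; the 3-OH comes from enolate hydroxylation.
3. The γ-lactone with its O-bearing quaternary centre comes from a desymmetrising Baeyer–Villiger ring expansion of 4-(dichloromethyl)-4-hydroxycyclohexanone (six- to seven-membered), then lactone transposition in the flask (seven- to five-membered).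
4. That ketone comes from LiCHCl2 and cyclohexane-1,4-dione; the benzoic acid comes from resorcinol (Kolbe–Schmitt, 4-O-methylation).
5. Ring order: benzene ring (bought), oxepanone, oxolanone, pyranone.

## Route

Step 1
Reactants: 1 resorcinol
Product: 2 2,4-dihydroxybenzoic acid
Conditions: KHCO3 (5 equiv), H2O, CO2 (1 atm), 100 °C, 2 h; then HCl
Reagents that add atoms: carbon dioxide (supplied as KHCO3/CO2), O=C=O
Why: Kolbe–Schmitt carboxylation; the resorcinol anion attacks CO2 at C4 (ortho to one OH, para to the other), and at about 100 °C in water this isomer is the main product.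

Step 2
Reactants: 2 2,4-dihydroxybenzoic acid
Product: 3 2-hydroxy-4-methoxybenzoic acid
Conditions: Me2SO4 (1.1 equiv), NaOH (3 equiv), H2O, 20–30 °C; then 80 °C, 30 min; HCl
Reagents that add atoms: dimethyl sulfate, COS(=O)(=O)OC
Why: Selective Williamson O-methylation; the 2-OH is held in a hydrogen bond to the carboxylate, so only the 4-phenoxide is alkylated, and the carboxylate is not methylated in water.

Step 3
Reactants: 4 cyclohexane-1,4-dione
Product: 5 4-(dichloromethyl)-4-hydroxycyclohexan-1-one
Conditions: CH2Cl2, n-BuLi, THF, −100 °C (LiCHCl2); add to 4 (3 equiv), THF, −100 to −78 °C; AcOH, −78 °C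
Reagents that add atoms: dichloromethane, ClCCl
Why: 1,2-addition of dichloromethyllithium (Köbrich carbenoid) to one carbonyl; excess dione limits double addition, the cold acid quench prevents closure to a chloroepoxide, and no stereocentre is formed.

Step 4
Reactants: 5 4-(dichloromethyl)-4-hydroxycyclohexan-1-one
Product: 7 (5R)-5-(dichloromethyl)-5-(2-hydroxyethyl)oxolan-2-one, via hydroxy oxepanone 6 (not isolated)
Conditions: Sc(OTf)3 (10 mol%), N,N′-dioxide ligand from pipecolic acid with 2,6-diisopropylanilide arms (12 mol%, enantiomer chosen for 5R), mCPBA (1.3 equiv), EtOAc, −20 °C, 24 h; then 25 °C, 3 h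
Reagents that add atoms: mCPBA (3-chloroperoxybenzoic acid), OOC(=O)c1cccc(Cl)c1
Why: Proposed new method: the Sc(OTf)3/N,N′-dioxide complex (trivalent scandium) activates the ketone for peracid addition and holds the Criegee adduct in a chiral pocket, while the axial 4-OH hydrogen-bonds to a ligand amide oxygen and the equatorial CHCl2 locks the chair, so only one of the two enantiotopic α-CH2 groups lies antiperiplanar to the O–O bond and migrates (1,2-shift to oxygen with retention, six- to seven-membered ring), which makes the carbinol carbon the (R) stereocentre; the γ-hydroxyl of 6 then attacks the lactone carbonyl under the same Lewis acid (seven- to five-membered ring) to give 7; the closest known reactions are the Sc(OTf)3/N,N′-dioxide Baeyer–Villiger desymmetrisation of 4-monosubstituted cyclohexanones and the enzymatic oxidation of 4-hydroxy-4-methylcyclohexanone, neither shown with a small-molecule catalyst on a 4-hydroxy-4-(dihalomethyl) ketone.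

Step 5
Reactants: 7 (5R)-5-(dichloromethyl)-5-(2-hydroxyethyl)oxolan-2-one
Product: 8 2-[(2R)-2-(dichloromethyl)-5-oxooxolan-2-yl]acetic acid
Conditions: TEMPO (7 mol%), NaClO2 (2 equiv), NaOCl (2 mol%), MeCN/phosphate buffer pH 6.7, 35 °C; HCl to pH 2
Reagents that add atoms: sodium chlorite, [Na+].[O-]Cl=O
Why: TEMPO/chlorite oxidation (Anelli–Zhao type) takes the primary alcohol to the acid without touching the lactone or CHCl2, and the acid can be recrystallised to raise the ee from step 4.

Step 6
Reactants: 8 2-[(2R)-2-(dichloromethyl)-5-oxooxolan-2-yl]acetic acid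
Product: 9 2-[(2R,4S)-2-(dichloromethyl)-4-hydroxy-5-oxooxolan-2-yl]acetic acid
Conditions: NaN(SiMe3)2 (2.3 equiv), THF, −78 °C; (+)-(camphorsulfonyl)oxaziridine (1.5 equiv), −78 to −40 °C; HCl
Reagents that add atoms: (+)-(camphorsulfonyl)oxaziridine, O=S1(=O)C[C@@]23CC[C@@H](C2(C)C)C[C@@]34N1O4
Why: Davis hydroxylation of the lactone enolate (the carboxylate arm is not enolised as its salt); the chiral oxaziridine, helped by the sodium carboxylate arm blocking its own face, delivers oxygen trans to the CH2CO2H arm, that is cis to CHCl2, which sets the (4S) centre.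

Step 7
Reactants: 9 2-[(2R,4S)-2-(dichloromethyl)-4-hydroxy-5-oxooxolan-2-yl]acetic acid
Product: 11 dimethylsulfoxonium 3-[(2R,4S)-2-(dichloromethyl)-4-hydroxy-5-oxooxolan-2-yl]-2-oxopropan-1-ide, via acyl imidazole 10 (not isolated)
Conditions: CDI (1.05 equiv), THF, 20 °C, 1 h; then Me3S(O)I (3 equiv)/KOtBu (3 equiv), THF, 0 to 20 °C
Reagents that add atoms: trimethylsulfoxonium iodide, C[S+](C)(C)=O.[I-]; 1,1′-carbonyldiimidazole (its imidazolyl group sits only in 10), O=C(n1ccnc1)n1ccnc1
Why: Acyl substitution of the acyl imidazole by dimethylsulfoxonium methylide gives the stabilised β-keto sulfoxonium ylide; the activated acid is far more electrophilic than the γ-lactone, and the 3-OH (as alkoxide) is trans to the arm, so it neither lactonises nor lets C3 epimerise.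

Step 8
Reactants: 3 2-hydroxy-4-methoxybenzoic acid; 11 dimethylsulfoxonium 3-[(2R,4S)-2-(dichloromethyl)-4-hydroxy-5-oxooxolan-2-yl]-2-oxopropan-1-ide
Product: 13 (3S,5R)-5-(dichloromethyl)-3-hydroxy-5-[(8-hydroxy-6-methoxy-1-oxo-1H-isochromen-3-yl)methyl]oxolan-2-one, via keto acid 12 (not isolated)
Conditions: [Cp*RhCl2]2 (4 mol%), AgSbF6 (16 mol%), NaOAc (0.5 equiv), HFIP, 60 °C, 12 h
Reagents that add atoms: none
Why: Carboxylate-directed ortho C–H activation by the Cp*Rh catalyst (trivalent rhodium), carbene formation from the ylide with loss of DMSO, migratory insertion and protonation give keto acid 12, which cyclodehydrates (enol lactonisation) to the isocoumarin; only one ortho C–H is free, so the regiochemistry is fixed, and no stereocentre is touched.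

## Compound list

1 | resorcinol | Oc1cccc(O)c1 | starting material
2 | 2,4-dihydroxybenzoic acid | OC(=O)c1ccc(O)cc1O | intermediate
3 | 2-hydroxy-4-methoxybenzoic acid | COc1ccc(C(=O)O)c(O)c1 | intermediate
4 | cyclohexane-1,4-dione | O=C1CCC(=O)CC1 | starting material
5 | 4-(dichloromethyl)-4-hydroxycyclohexan-1-one | O=C1CCC(O)(C(Cl)Cl)CC1 | intermediate
6 | (5R)-5-(dichloromethyl)-5-hydroxyoxepan-2-one | O=C1CC[C@](O)(C(Cl)Cl)CCO1 | intermediate
7 | (5R)-5-(dichloromethyl)-5-(2-hydroxyethyl)oxolan-2-one | OCC[C@@]1(C(Cl)Cl)CCC(=O)O1 | intermediate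
8 | 2-[(2R)-2-(dichloromethyl)-5-oxooxolan-2-yl]acetic acid | OC(=O)C[C@@]1(C(Cl)Cl)CCC(=O)O1 | intermediate
9 | 2-[(2R,4S)-2-(dichloromethyl)-4-hydroxy-5-oxooxolan-2-yl]acetic acid | OC(=O)C[C@@]1(C(Cl)Cl)C[C@H](O)C(=O)O1 | intermediate
10 | 1-{[(2R,4S)-2-(dichloromethyl)-4-hydroxy-5-oxooxolan-2-yl]acetyl}-1H-imidazole | O=C(C[C@@]1(C(Cl)Cl)C[C@H](O)C(=O)O1)n1ccnc1 | intermediate
11 | dimethylsulfoxonium 3-[(2R,4S)-2-(dichloromethyl)-4-hydroxy-5-oxooxolan-2-yl]-2-oxopropan-1-ide | CS(C)(=O)=CC(=O)C[C@@]1(C(Cl)Cl)C[C@H](O)C(=O)O1 | intermediate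
12 | 2-{3-[(2R,4S)-2-(dichloromethyl)-4-hydroxy-5-oxooxolan-2-yl]-2-oxopropyl}-6-hydroxy-4-methoxybenzoic acid | COc1cc(O)c(C(=O)O)c(CC(=O)C[C@@]2(C(Cl)Cl)C[C@H](O)C(=O)O2)c1 | intermediate
13 | (3S,5R)-5-(dichloromethyl)-3-hydroxy-5-[(8-hydroxy-6-methoxy-1-oxo-1H-isochromen-3-yl)methyl]oxolan-2-one | COc1cc(O)c2c(=O)oc(C[C@@]3(C(Cl)Cl)C[C@H](O)C(=O)O3)cc2c1 | target

## Step count and risks

Total steps: 8. Longest linear sequence: 6 (steps 3 to 8).

**Step 4 (the new desymmetrising ring expansion).** The ee depends on the catalyst telling OH from CHCl2 at a remote carbon, and the chair bias may be too small. The fallback sets out from 5 and comes back at 8, using known enamine chemistry in place of the Baeyer–Villiger step. L-Proline (20 mol%) and nitrosobenzene in DMSO give, by desymmetrising α-aminoxylation (axial attack syn to the axial 4-OH), the anilinooxy ketone F1. Zn dust in AcOH cleaves the N–O bond to the dihydroxy ketone F2. NaIO4 in THF/H2O cuts the ketol to the seco aldehyde acid F3, which closes in the flask to the lactone aldehyde F4. Pinnick oxidation (NaClO2, NaH2PO4, 2-methylbut-2-ene) then gives 8, so step 5 is not needed.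

**Step 6 (C3 hydroxylation).** The new centre is 1,3 to a quaternary carbon whose two substituents differ little in size, so the diastereoselectivity may be low or reversed. The fallback sets out from 8 and comes back at 9. Hydroxylation with racemic 2-(phenylsulfonyl)-3-phenyloxaziridine gives 9 together with the epimeric hydroxy acid F5. Dess–Martin periodinane converts both into the keto lactone F6. Asymmetric transfer hydrogenation with RuCl(p-cymene)[(S,S)-TsDPEN] in HCO2H/Et3N (or its antipode, chosen in one test run) sets C3 under catalyst control, aided by hydride delivery anti to CHCl2, and returns 9.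

**Step 8 (C–H annulation with a free salicylic acid).** The ortho phenol can chelate rhodium or undergo O–H insertion, and the β-acyloxy ketone 12 can eliminate before it cyclises. The fallback sets out from 2 and 11 and comes back at 13. Exhaustive methylation of 2 (Me2SO4 in excess, aq NaOH, then reflux) gives 2,4-dimethoxybenzoic acid F7. Annulation of F7 with 11 under the same rhodium conditions passes through the dimethoxy keto acid F8 to the dimethoxy isocoumarin F9. BCl3 in CH2Cl2 (−78 to 0 °C) then cleaves only the 8-OMe next to the lactone carbonyl and gives 13.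

Further compounds
F1 | step 4 | (2R,4R)-2-(anilinooxy)-4-(dichloromethyl)-4-hydroxycyclohexan-1-one | O=C1[C@H](ONc2ccccc2)C[C@@](O)(C(Cl)Cl)CC1
F2 | step 4 | (2R,4R)-4-(dichloromethyl)-2,4-dihydroxycyclohexan-1-one | O=C1[C@H](O)C[C@@](O)(C(Cl)Cl)CC1
F3 | step 4 | (4R)-4-(dichloromethyl)-4-hydroxy-6-oxohexanoic acid | O=CC[C@@](O)(C(Cl)Cl)CCC(=O)O
F4 | step 4 | 2-[(2R)-2-(dichloromethyl)-5-oxooxolan-2-yl]acetaldehyde | O=CC[C@@]1(C(Cl)Cl)CCC(=O)O1
F5 | step 6 | 2-[(2R,4R)-2-(dichloromethyl)-4-hydroxy-5-oxooxolan-2-yl]acetic acid | OC(=O)C[C@@]1(C(Cl)Cl)C[C@@H](O)C(=O)O1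
F6 | step 6 | 2-[(2R)-2-(dichloromethyl)-4,5-dioxooxolan-2-yl]acetic acid | OC(=O)C[C@@]1(C(Cl)Cl)CC(=O)C(=O)O1
F7 | step 8 | 2,4-dimethoxybenzoic acid | COc1ccc(C(=O)O)c(OC)c1
F8 | step 8 | 2-{3-[(2R,4S)-2-(dichloromethyl)-4-hydroxy-5-oxooxolan-2-yl]-2-oxopropyl}-4,6-dimethoxybenzoic acid | COc1cc(OC)c(C(=O)O)c(CC(=O)C[C@@]2(C(Cl)Cl)C[C@H](O)C(=O)O2)c1
F9 | step 8 | (3S,5R)-5-(dichloromethyl)-5-[(6,8-dimethoxy-1-oxo-1H-isochromen-3-yl)methyl]-3-hydroxyoxolan-2-one | COc1cc(OC)c2c(=O)oc(C[C@@]3(C(Cl)Cl)C[C@H](O)C(=O)O3)cc2c1
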